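The numbers in the tables were computed for an exercise, noise included.

**The decision.** Count the reagent before choosing what the grey flask gets at 25 min.

| flask | substrate | reagent | temperature | remark | time |
|---|---|---|---|---|---|
| grey | 0.050 M | 0.50 equiv | 40 °C | the very flask that is asked about, followed so far |  |
| amber | 0.075 M | 0.50 equiv | 46 °C | run made earlier |  |
| flask | 0.050 M | 0.500 equiv | 40 °C |  | 25 min |

- grey (time / min: target / %): 0.833: 0.7; 2.50: 10.5; 4.00: 15.1; 6.00: 15.6; 10.0: 14.0; 12.0: 12.9; 15.0: 11.3
- amber (time / min: target / %): 0.833: 6.7; 1.33: 9.7; 2.00: 10.6; 3.00: 10.6; 4.00: 12.0; 6.00: 10.6; 10.0: 10.3

(each reading ± 1 percentage point)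

- north-east: at 25 min raise the temperature by 10 K, then wait 50 min
- west: at 25 min add reagent, 50.0% of the amount charged, then wait 50 min
- north-west: change nothing and wait 50 min more
- south-east: at 25 min take out 90% of the by-product then present, then wait 50 min

- the volume of additions can be left aside
- what was read earlier has a scatter of 1 percentage point, one standard deviation

- target, in percent of the substrate first charged, at 25 min
- what to do for the largest gain in target; "none" if nothing gains more than 2 percentage points (north-east / west / north-west / south-east / none)
- target present, in percent of the substrate first charged, after west
- target present, in percent of the substrate first charged, after south-east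

**Two ends.** The early end of the grey run is a rise to a peak, read as 15.6% at 6.00 min, and a slide after it. The late end serves better, because 25 min lies beyond the last reading at 15.0 min. There the grey run reads 11.3%, and the amber run reads 10.3% at 10.0 min. These stand 1 percentage point apart against a scatter of 1 point, although substrate and temperature differ. What the two runs have in common is 0.50 equiv of reagent.

**Reagent share.** Assume one reagent per substrate. Then c(reagent) starts at 0.0250 M against c(substrate) at 0.050 M, so reagent is the limiting reagent, and the tail should grow with the reagent charged. Hence the reagent share, late target per equivalent of reagent charged: 22.6%, a reading that carries its scatter. The amber run gives 20.6%. The grey run was still falling at its last reading, so its value may lie on the high side.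

**The choice.** At 25 min the share gives 11.3% in the grey flask. Waiting and south-east leave the reagent count unchanged, so this reckoning keeps the same figure for both. The amber run, hotter but also more concentrated, shows no larger share, so it gives no ground to expect a gain from heat. West raises the reagent to 0.750 equiv, and the share then gives 16.9% of target, an estimated gain of 5.7 points, above the margin. The 50 min that follow are longer than the grey run so far, so the late share is the figure to use, not the peak. So west is the choice.

**The forecast.** It says 8.7% now (6.8% to 10.5%), west as the move, 11% after west and 4.5% after south-east, where “Removing by-product takes away material that could return”, and this reckoning stands higher on each number.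

**The result.** The flask gives 11.0% at 25 min, and west gains 5.1 points, reaching 16.1%, while south-east gives 10.7%. At 25.0 min the flask holds 0.0526% of its reagent and 49.8% of its substrate. Read back, the share after west is 21.5%, against 22.6% from the grey reading.

    substrate + reagent → intermediate + by-product (k = 11.0 /M/min, Ea = 50.0 kJ/mol)
    intermediate ⇌ target (K = 1.60, k = 0.380 /min, Ea = 100 kJ/mol, ΔH = −63.0 kJ/mol)
    intermediate ⇌ isomer of the product A (K = 3.10, k = 0.170 /min, Ea = 97.0 kJ/mol, ΔH = −77.0 kJ/mol)
    2 substrate → homo dimer (k = 0.00290 /M/min, Ea = 75.0 kJ/mol)
    target ⇌ isomer of the product B (K = 1.10, k = 0.110 /min, Ea = 92.0 kJ/mol, ΔH = −11.0 kJ/mol)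
    (constants at 40 °C)

**Second flask.** A flask like this one, charged with 0.850 equiv of reagent, should hold 19.2% of target at 25 min by the reagent share. The simulation gives 18.6%.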